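A one-step world needs one constant: substrate falls exponentially, and its exposure θ, the natural logarithm of charged over remaining substrate, serves as the clock of the flask. In the north run, with 0.60 M of substrate under gas held at 20 mM, θ reaches 1.20 by 6.00 h, a mean first-step constant of 0.200 h⁻¹. But substrate here feeds a chain, through mono, bis and tris adduct to tetra adduct, and the questions concern the far end of it.

| setting | north | winter | autumn | dawn |
|---|---|---|---|---|
| substrate | 0.60 M | 0.30 M | 0.30 M | 0.30 M |
| gas | 20 mM (held) | 20 mM (held) | 20 mM (held) | 20 mM (held) |
| remark | run made earlier |  |  |  |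
| time |  | 3.0 d | 2.5 d | 4.0 d |

north run (percent of the substrate charged)

| time / h | mono adduct / % | tris adduct / % | tetra adduct / % | bis adduct / % | substrate / % |
|---|---|---|---|---|---|
| 0.500 | 6.9 | 0 | 0 | 0 | 92.3 |
| 0.833 | 12.7 | 0 | 0 | 0.2 | 87.7 |
| 1.33 | 19.0 | 0.1 | 0.2 | 0.7 | 80.3 |
| 2.00 | 27.1 | 0.4 | 0.3 | 2.3 | 71.3 |
| 4.00 | 45.9 | 0 | 0.3 | 6.7 | 47.6 |
| 6.00 | 55.7 | 0.7 | 0.5 | 14.8 | 30.1 |

(scatter of a reading: 0.3 percentage points)

- at the start none of the gas is in solution

1. which of these there is most of at the end, counted by the substrate in it, winter (bis adduct / tetra adduct / tris adduct / mono adduct)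
2. which of these there is most of at the end, counted by the substrate in it, autumn (bis adduct / tetra adduct / tris adduct / mono adduct)
3. which of these there is most of at the end, counted by the substrate in it, dawn (bis adduct / tetra adduct / tris adduct / mono adduct)
4. the largest of these amounts at the end, in percent of the substrate charged, winter
5. the largest of these amounts at the end, in percent of the substrate charged, autumn
6. the largest of these amounts at the end, in percent of the substrate charged, dawn

The ledger follows the substrate, the limiting reagent here since the gas is held, at the last north reading: 30.1% unreacted, 55.7% in mono adduct, 14.8% in bis adduct, 0.7% in tris adduct and 0.5% in tetra adduct. The entries sum to 102%, an overrun of 1.8 percentage points with each reading good to 0.3 points. The tris and tetra entries together, 1.20%, are smaller than that overrun.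

Replacing the rising bis curve by its mean over the run, with the area counted from 2.00 h onward, gives 5.08%; the dropped early hours add under 0.77 points. Then ρ = 0.197, the leak ratio: the fraction of bis adduct passed onward per unit of exposure. Since the leak entries lie within the overrun, this reading of ρ is taken as a ceiling rather than a constant. The reckoning here takes the north constant: autumn's 2.5 d is then an exposure of 12.0, and even at the ceiling bis adduct keeps 9.40% of itself. Below the ceiling it keeps more, but the ledger sets no lower bound on ρ, and keeping that share of itself does not put bis adduct in the lead, so this reckoning leaves the leader open.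

The forecast commits where this reckoning does not: it puts tetra adduct on top, at 97% in winter, 95% in autumn and 99% at dawn, on the ground that “Bis should be nearly gone, leaving tetra dominant”.

The flasks end with bis adduct in the lead: 64.7% in winter, 70.7% in autumn, 54.2% at dawn.

    substrate + coupling partner → mono adduct + by-product (k = 0.00643 M⁻¹ s⁻¹)
    coupling partner + mono adduct → bis adduct + by-product (k = 0.00210 M⁻¹ s⁻¹)
    coupling partner + bis adduct → tris adduct + by-product (k = 1.05 × 10⁻⁴ M⁻¹ s⁻¹)
    coupling partner + tris adduct → tetra adduct + by-product (k = 1.11 × 10⁻⁴ M⁻¹ s⁻¹)
    gas ⇌ coupling partner, rate k5*(csat - [coupling partner]) (kL = 0.00214 s⁻¹)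
    coupling partner → decomposed reagent (k = 1.91 × 10⁻⁵ s⁻¹)

With the step from bis to tris adduct struck out, winter ends at 100% bis adduct. In the dawn flask, the coupling partner stands at 0.0196 M, so the span from 2.00 d to 4.00 d is an exposure of 21.7. At the ceiling ρ, the 77.0% of bis adduct present at the start of that span falls to 1.07%, while the dawn flask holds 54.2%.

The readings were computed for substances that don't exist; noise was put on by code.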